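**Plan**

1. Numbering (daucane): C1 = methyl-bearing ring-fusion carbon, C4 = isopropyl carbinol, C5 = ring-fusion CH, C6 and C10 = ester carbinols, C7 = ring CH2, C8=C9 = ring olefin.
2. Cuts, in retrosynthetic order: the two angelate C–O bonds; the C8=C9 olefin of the seven-membered ring (ring-closing metathesis); the C10 carbinol back to a Sharpless epoxide of an (E)-allylic alcohol; the C4–isopropyl bond; the C5–C6 and C1–C10 bonds (one-pot conjugate addition/aldol on 3-methylcyclopent-2-en-1-one).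
3. Feature used: C8=C9 is a trisubstituted olefin inside the seven-membered ring, flanked by the C10 carbinol and the C7 methylene. Opening it leaves a vinyl carbinol arm on C1 and a methallyl carbinol arm on C5, trans on adjacent carbons of the cyclopentane ring.
4. Forward order: cyclopentane ring with C1, C5, C6 and C4 (steps 3–4), then the C10 carbinol (steps 5–8), then the seven-membered ring (step 9), the angelates last (step 10).
5. Stereochemistry: C1 from a chiral copper catalyst; C5 and C6 from the aldol (face away from the bulky α-silylalkenyl group, chair transition state, anti); C4 from attack anti to the C5 side chain; C10 from Sharpless epoxidation with L-(+)-tartrate.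
6. Helper group: a trimethylsilyl group on the future C10 steers the hydroalumination, makes the C1 substituent large for the aldol, and is removed by fluoride in step 5.

Key step: step 9

**Route**

Step 1
Reactants: 1 3-(trimethylsilyl)prop-2-yn-1-ol
Product: 2 tert-butyldimethyl{[3-(trimethylsilyl)prop-2-yn-1-yl]oxy}silane
Conditions: t-BuMe2SiCl, imidazole, CH2Cl2, 23 °C
Reagents that add atoms: tert-butyldimethylsilyl chloride, CC(C)(C)[Si](C)(C)Cl
Why: Standard O-silylation of a primary alcohol (silyl ether formation); the ether keeps the hydroxyl from consuming i-Bu2AlH in step 3.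

Step 2
Reactants: 3 3-methylbut-3-en-1-ol
Product: 4 3-methylbut-3-enal
Conditions: Dess–Martin periodinane, pyridine, CH2Cl2, 0 °C; filtered cold solution used at once
Reagents that add atoms: none
Why: Buffered Dess–Martin oxidation of a homoallylic primary alcohol should give the β,γ-unsaturated aldehyde without moving the double bond into conjugation.

Step 3
Reactants: 2 tert-butyldimethyl{[3-(trimethylsilyl)prop-2-yn-1-yl]oxy}silane, 5 3-methylcyclopent-2-en-1-one, 4 3-methylbut-3-enal
Product: 8 (2S,3S)-3-[(Z)-3-{[tert-butyl(dimethyl)silyl]oxy}-1-(trimethylsilyl)prop-1-en-1-yl]-2-[(1S)-1-hydroxy-3-methylbut-3-en-1-yl]-3-methylcyclopentan-1-one, via alkenylalane 6 (not isolated), via aluminium enolate 7 (not isolated)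
Conditions: i-Bu2AlH, hexanes/THF, 55 °C; then 5, CuCl2·2H2O (5 mol%), chiral sulfonate-bearing imidazolinium salt (carbene precursor, 5.5 mol%), THF, −15 °C; then 4, −78 to −40 °C; aq. potassium sodium tartrate
Reagents that add atoms: none
Why: syn-Hydroalumination of the silylalkyne places aluminium on the silicon-bearing carbon (6, Si cis to CH2OSi); copper-catalysed enantioselective conjugate addition of this silyl-substituted alkenylaluminium to the β-methyl enone, with the ligand enantiomer chosen for the 3S product, sets the quaternary C1 and gives enolate 7, which adds to 4 through a Zimmerman–Traxler chair (tandem conjugate addition–aldol), the cyclic E-enolate giving the anti aldol (C6) and the aldehyde entering C5 on the face away from the bulky α-silylalkenyl group (C5 side chain trans to the future C10).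

Step 4
Reactants: 8 (2S,3S)-3-[(Z)-3-{[tert-butyl(dimethyl)silyl]oxy}-1-(trimethylsilyl)prop-1-en-1-yl]-2-[(1S)-1-hydroxy-3-methylbut-3-en-1-yl]-3-methylcyclopentan-1-one
Product: 9 (1R,2S,3S)-3-[(Z)-3-{[tert-butyl(dimethyl)silyl]oxy}-1-(trimethylsilyl)prop-1-en-1-yl]-2-[(1S)-1-hydroxy-3-methylbut-3-en-1-yl]-3-methyl-1-(propan-2-yl)cyclopentan-1-ol
Conditions: i-PrMgCl (3.5 equiv), CeCl3 (3.5 equiv), THF, −78 to 0 °C; aq. NH4Cl
Reagents that add atoms: isopropylmagnesium chloride, CC(C)[Mg]Cl
Why: 1,2-Addition of the low-basicity reagent from i-PrMgCl and CeCl3 to an enolizable ketone (organocerium addition); the first equivalent makes the C6 alkoxide, whose chelate to the C4 carbonyl together with the pseudoaxial C1 methyl shields one face, so isopropyl should enter anti to the C5 side chain and leave the C4 hydroxyl cis to it.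

Step 5
Reactants: 9 (1R,2S,3S)-3-[(Z)-3-{[tert-butyl(dimethyl)silyl]oxy}-1-(trimethylsilyl)prop-1-en-1-yl]-2-[(1S)-1-hydroxy-3-methylbut-3-en-1-yl]-3-methyl-1-(propan-2-yl)cyclopentan-1-ol
Product: 11 (1R,2S,3R)-3-[(E)-3-hydroxyprop-1-en-1-yl]-2-[(1S)-1-hydroxy-3-methylbut-3-en-1-yl]-3-methyl-1-(propan-2-yl)cyclopentan-1-ol, via vinylsilane triol 10 (not isolated)
Conditions: Bu4NF (5 equiv), THF, 23 °C; then DMSO, 60 °C
Reagents that add atoms: none
Why: Fluoride cleaves the silyl ether and the freed primary alkoxide, held cis to the trimethylsilyl group across the double bond, takes silicon from carbon in a 1,4-Brook rearrangement; protonation of the vinyl carbanion with retention and cleavage of the new O–Si bond should leave the (E)-allylic alcohol.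

Step 6
Reactants: 11 (1R,2S,3R)-3-[(E)-3-hydroxyprop-1-en-1-yl]-2-[(1S)-1-hydroxy-3-methylbut-3-en-1-yl]-3-methyl-1-(propan-2-yl)cyclopentan-1-ol
Product: 12 (1R,2S,3S)-2-[(1S)-1-hydroxy-3-methylbut-3-en-1-yl]-3-[(2S,3S)-3-(hydroxymethyl)oxiran-2-yl]-3-methyl-1-(propan-2-yl)cyclopentan-1-ol
Conditions: Ti(OiPr)4 (20 mol%), L-(+)-diisopropyl tartrate (24 mol%), t-BuOOH, 4 Å molecular sieves, CH2Cl2, −20 °C
Reagents that add atoms: tert-butyl hydroperoxide, CC(C)(C)OO
Why: Sharpless asymmetric epoxidation: only the olefin of the allylic alcohol is activated through titanium, so the methallyl group is spared, and L-(+)-tartrate on an (E)-allylic alcohol delivers oxygen to the face that gives the (2S,3S)-oxirane, which fixes C10 by reagent control.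

Step 7
Reactants: 12 (1R,2S,3S)-2-[(1S)-1-hydroxy-3-methylbut-3-en-1-yl]-3-[(2S,3S)-3-(hydroxymethyl)oxiran-2-yl]-3-methyl-1-(propan-2-yl)cyclopentan-1-ol
Product: 13 (1R,2S,3S)-2-[(1S)-1-hydroxy-3-methylbut-3-en-1-yl]-3-[(2S,3R)-3-(iodomethyl)oxiran-2-yl]-3-methyl-1-(propan-2-yl)cyclopentan-1-ol
Conditions: I2, PPh3, imidazole, THF, 0 °C
Reagents that add atoms: iodine, II
Why: Appel-type iodination of the primary alcohol through its alkoxyphosphonium salt; the hindered secondary and tertiary hydroxyls and the epoxide should not react at 0 °C, and no stereocentre is touched (the C3 oxirane descriptor changes by priority only).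

Step 8
Reactants: 13 (1R,2S,3S)-2-[(1S)-1-hydroxy-3-methylbut-3-en-1-yl]-3-[(2S,3R)-3-(iodomethyl)oxiran-2-yl]-3-methyl-1-(propan-2-yl)cyclopentan-1-ol
Product: 14 (1R,2S,3S)-2-[(1S)-1-hydroxy-3-methylbut-3-en-1-yl]-3-[(1R)-1-hydroxyprop-2-en-1-yl]-3-methyl-1-(propan-2-yl)cyclopentan-1-ol
Conditions: Zn dust, EtOH, 70 °C
Reagents that add atoms: none
Why: Zinc inserts into the C–I bond and the organozinc opens the adjacent epoxide by β-elimination (reductive opening of a 2,3-epoxy iodide), giving the transposed allylic alcohol; the C10–O bond is not broken, so C10 keeps the configuration set in step 6 (descriptor R by priority change).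

Step 9
Reactants: 14 (1R,2S,3S)-2-[(1S)-1-hydroxy-3-methylbut-3-en-1-yl]-3-[(1R)-1-hydroxyprop-2-en-1-yl]-3-methyl-1-(propan-2-yl)cyclopentan-1-ol
Product: 15 (3R,3aS,4S,8R,8aS)-6,8a-dimethyl-3-(propan-2-yl)-1,2,3,3a,4,5,8,8a-octahydroazulene-3,4,8-triol
Conditions: second-generation Grubbs catalyst (5 mol%), 1,4-benzoquinone (10 mol%), CH2Cl2 (2 mM), 40 °C
Reagents that add atoms: none
Why: Ring-closing olefin metathesis: the ruthenium alkylidene of the catalyst loads on the monosubstituted vinyl group of the C10 carbinol, adds across the 1,1-disubstituted olefin of the methallyl arm in a [2+2] step, and the ruthenacyclobutane collapses to the C8=C9 olefin with loss of ethene. The closest known reaction type is ring-closing metathesis of an allylic-alcohol diene to a cycloheptene with a trisubstituted double bond, as used for hydroazulene terpenoids. The seven-membered ring is the only ring closed; it forms by intramolecular alkylidene transfer between two arms that sit trans on the adjacent carbons C1 and C5 of the cyclopentane, giving the trans-fused bicyclo[5.3.0]decene, and the ring size enforces the cis olefin geometry. No stereocentre is created, and C1, C4, C5, C6 and C10 are carried through because no bond at these centres is touched. The step needs cyclization to beat oligomerization and redox isomerization of the C10 allylic alcohol to an ethyl ketone; the substrate holds only two olefins on vicinal arms (one ring size possible), and high dilution with 1,4-benzoquinone as hydride scavenger should secure the rest.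

Step 10
Reactants: 15 (3R,3aS,4S,8R,8aS)-6,8a-dimethyl-3-(propan-2-yl)-1,2,3,3a,4,5,8,8a-octahydroazulene-3,4,8-triol
Product: 16 (3R,3aS,4S,8R,8aS)-3-hydroxy-6,8a-dimethyl-3-(propan-2-yl)-1,2,3,3a,4,5,8,8a-octahydroazulene-4,8-diyl bis[(2Z)-2-methylbut-2-enoate]
Conditions: (2Z)-2-methylbut-2-enoic acid (6 equiv), 2,4,6-trichlorobenzoyl chloride, Et3N, toluene, 23 °C; then 15, 80 °C
Reagents that add atoms: (2Z)-2-methylbut-2-enoic acid (angelic acid), C/C=C(/C)C(=O)O
Why: Yamaguchi-type mixed-anhydride esterification run without a nucleophilic amine catalyst, conditions under which the Z-configured angeloyl group should not isomerize to tigloyl; the two secondary hydroxyls are acylated while the tertiary C4 hydroxyl next to isopropyl stays free.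

**Compound list**

1 | 3-(trimethylsilyl)prop-2-yn-1-ol | C[Si](C)(C)C#CCO | starting material
2 | tert-butyldimethyl{[3-(trimethylsilyl)prop-2-yn-1-yl]oxy}silane | C[Si](C)(C)C#CCO[Si](C)(C)C(C)(C)C | intermediate
3 | 3-methylbut-3-en-1-ol | CC(=C)CCO | starting material
4 | 3-methylbut-3-enal | CC(=C)CC=O | intermediate
5 | 3-methylcyclopent-2-en-1-one | CC1=CC(=O)CC1 | starting material
6 | [(Z)-3-{[tert-butyl(dimethyl)silyl]oxy}-1-(trimethylsilyl)prop-1-en-1-yl]bis(2-methylpropyl)alane | CC(C)C[Al](CC(C)C)/C([Si](C)(C)C)=C/CO[Si](C)(C)C(C)(C)C | intermediate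
7 | {[(3S)-3-[(Z)-3-{[tert-butyl(dimethyl)silyl]oxy}-1-(trimethylsilyl)prop-1-en-1-yl]-3-methylcyclopent-1-en-1-yl]oxy}bis(2-methylpropyl)alane | CC(C)C[Al](CC(C)C)OC1=C[C@](C)(CC1)/C([Si](C)(C)C)=C/CO[Si](C)(C)C(C)(C)C | intermediate
8 | (2S,3S)-3-[(Z)-3-{[tert-butyl(dimethyl)silyl]oxy}-1-(trimethylsilyl)prop-1-en-1-yl]-2-[(1S)-1-hydroxy-3-methylbut-3-en-1-yl]-3-methylcyclopentan-1-one | C=C(C)C[C@H](O)[C@H]1C(=O)CC[C@]1(C)/C([Si](C)(C)C)=C/CO[Si](C)(C)C(C)(C)C | intermediate
9 | (1R,2S,3S)-3-[(Z)-3-{[tert-butyl(dimethyl)silyl]oxy}-1-(trimethylsilyl)prop-1-en-1-yl]-2-[(1S)-1-hydroxy-3-methylbut-3-en-1-yl]-3-methyl-1-(propan-2-yl)cyclopentan-1-ol | C=C(C)C[C@H](O)[C@H]1[C@](O)(C(C)C)CC[C@]1(C)/C([Si](C)(C)C)=C/CO[Si](C)(C)C(C)(C)C | intermediate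
10 | (1R,2S,3S)-3-[(Z)-3-hydroxy-1-(trimethylsilyl)prop-1-en-1-yl]-2-[(1S)-1-hydroxy-3-methylbut-3-en-1-yl]-3-methyl-1-(propan-2-yl)cyclopentan-1-ol | C=C(C)C[C@H](O)[C@H]1[C@](O)(C(C)C)CC[C@]1(C)/C([Si](C)(C)C)=C/CO | intermediate
11 | (1R,2S,3R)-3-[(E)-3-hydroxyprop-1-en-1-yl]-2-[(1S)-1-hydroxy-3-methylbut-3-en-1-yl]-3-methyl-1-(propan-2-yl)cyclopentan-1-ol | C=C(C)C[C@H](O)[C@H]1[C@](O)(C(C)C)CC[C@]1(C)/C=C/CO | intermediate
12 | (1R,2S,3S)-2-[(1S)-1-hydroxy-3-methylbut-3-en-1-yl]-3-[(2S,3S)-3-(hydroxymethyl)oxiran-2-yl]-3-methyl-1-(propan-2-yl)cyclopentan-1-ol | C=C(C)C[C@H](O)[C@H]1[C@](O)(C(C)C)CC[C@]1(C)[C@@H]2O[C@H]2CO | intermediate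
13 | (1R,2S,3S)-2-[(1S)-1-hydroxy-3-methylbut-3-en-1-yl]-3-[(2S,3R)-3-(iodomethyl)oxiran-2-yl]-3-methyl-1-(propan-2-yl)cyclopentan-1-ol | C=C(C)C[C@H](O)[C@H]1[C@](O)(C(C)C)CC[C@]1(C)[C@@H]2O[C@H]2CI | intermediate
14 | (1R,2S,3S)-2-[(1S)-1-hydroxy-3-methylbut-3-en-1-yl]-3-[(1R)-1-hydroxyprop-2-en-1-yl]-3-methyl-1-(propan-2-yl)cyclopentan-1-ol | C=C(C)C[C@H](O)[C@H]1[C@](O)(C(C)C)CC[C@]1(C)[C@H](O)C=C | intermediate
15 | (3R,3aS,4S,8R,8aS)-6,8a-dimethyl-3-(propan-2-yl)-1,2,3,3a,4,5,8,8a-octahydroazulene-3,4,8-triol | O[C@H]1CC(C)=C[C@@H](O)[C@@]2(C)CC[C@@](O)(C(C)C)[C@H]12 | intermediate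
16 | (3R,3aS,4S,8R,8aS)-3-hydroxy-6,8a-dimethyl-3-(propan-2-yl)-1,2,3,3a,4,5,8,8a-octahydroazulene-4,8-diyl bis[(2Z)-2-methylbut-2-enoate] | C/C=C(/C)C(=O)O[C@H]1CC(C)=C[C@@H](OC(=O)/C(C)=C\C)[C@@]2(C)CC[C@@](O)(C(C)C)[C@H]12 | target

**Step count and risks**

Total step count: 10.
Longest linear sequence: 9 steps (steps 1 and 3 to 10, from compound 1); step 2 is a one-step side branch.

Steps most likely to fail:

Step 3. The hydroalumination may place aluminium on the wrong carbon or the α-silyl alkenylalane may lose its geometry by isomerization. The crowded alkenyl group may transfer slowly with erosion of enantioselectivity. The aluminium enolate may add sluggishly to the enolizable aldehyde, which then self-condenses. The fallback sets out from 2 and comes back at 8. Hydrozirconation of 2 with Cp2Zr(H)Cl followed by iodinolysis should give (E)-tert-butyl{[3-iodo-3-(trimethylsilyl)prop-2-en-1-yl]oxy}dimethylsilane F1 with fixed geometry. Iodine–lithium exchange (t-BuLi) and transmetallation with Me2AlCl give a defined alkenyl(dimethyl)alane for the same copper-catalysed conjugate addition to 5, and the enolate is trapped with Me3SiOTf as trimethyl{[(3S)-3-[(Z)-3-{[tert-butyl(dimethyl)silyl]oxy}-1-(trimethylsilyl)prop-1-en-1-yl]-3-methylcyclopent-1-en-1-yl]oxy}silane F2, which is isolated. Cleavage of F2 with MeLi, exchange to the zinc enolate with ZnCl2 and addition of 4 at −78 °C should then return to 8.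

Step 4. The metal aldolate may undergo retro-aldol cleavage or enolization, the isopropyl reagent may reduce the ketone by β-hydride transfer, or the chelate may give poor facial selectivity. The fallback sets out from 8 and comes back at 11. Silylation of the side-chain hydroxyl (t-BuMe2SiOTf, 2,6-lutidine, −78 °C) should give (2S,3S)-3-[(Z)-3-{[tert-butyl(dimethyl)silyl]oxy}-1-(trimethylsilyl)prop-1-en-1-yl]-2-[(1S)-1-{[tert-butyl(dimethyl)silyl]oxy}-3-methylbut-3-en-1-yl]-3-methylcyclopentan-1-one F3, which can no longer cleave or chelate. Addition of i-PrMgCl/CeCl3, now under steric control alone, should give (1R,2S,3S)-3-[(Z)-3-{[tert-butyl(dimethyl)silyl]oxy}-1-(trimethylsilyl)prop-1-en-1-yl]-2-[(1S)-1-{[tert-butyl(dimethyl)silyl]oxy}-3-methylbut-3-en-1-yl]-3-methyl-1-(propan-2-yl)cyclopentan-1-ol F4. Treatment with Bu4NF as in step 5 removes both silyl ethers and the vinylic silyl group and returns to 11.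

Step 10. Acylation of the neopentylic C10 hydroxyl may stay incomplete, and the angeloyl group may isomerize from Z to E on prolonged heating. The fallback sets out from 15 and comes back at 16. Carbodiimide esterification (dicyclohexylcarbodiimide, 4-dimethylaminopyridine) of both secondary hydroxyls with 2-[bis(2,2,2-trifluoroethoxy)phosphoryl]propanoic acid should give (3R,3aS,4S,8R,8aS)-3-hydroxy-6,8a-dimethyl-3-(propan-2-yl)-1,2,3,3a,4,5,8,8a-octahydroazulene-4,8-diyl bis{2-[bis(2,2,2-trifluoroethoxy)phosphoryl]propanoate} F5. A twofold Still–Gennari olefination of F5 with acetaldehyde (KN(SiMe3)2, 18-crown-6, THF, −78 °C) then builds both Z-configured 2-methylbut-2-enoates under kinetic control and gives 16.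

**Further compounds**

F1 | step 3 | (E)-tert-butyl{[3-iodo-3-(trimethylsilyl)prop-2-en-1-yl]oxy}dimethylsilane | I/C([Si](C)(C)C)=C/CO[Si](C)(C)C(C)(C)C
F2 | step 3 | trimethyl{[(3S)-3-[(Z)-3-{[tert-butyl(dimethyl)silyl]oxy}-1-(trimethylsilyl)prop-1-en-1-yl]-3-methylcyclopent-1-en-1-yl]oxy}silane | C[Si](C)(C)OC1=C[C@](C)(CC1)/C([Si](C)(C)C)=C/CO[Si](C)(C)C(C)(C)C
F3 | step 4 | (2S,3S)-3-[(Z)-3-{[tert-butyl(dimethyl)silyl]oxy}-1-(trimethylsilyl)prop-1-en-1-yl]-2-[(1S)-1-{[tert-butyl(dimethyl)silyl]oxy}-3-methylbut-3-en-1-yl]-3-methylcyclopentan-1-one | C=C(C)C[C@H](O[Si](C)(C)C(C)(C)C)[C@H]1C(=O)CC[C@]1(C)/C([Si](C)(C)C)=C/CO[Si](C)(C)C(C)(C)C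
F4 | step 4 | (1R,2S,3S)-3-[(Z)-3-{[tert-butyl(dimethyl)silyl]oxy}-1-(trimethylsilyl)prop-1-en-1-yl]-2-[(1S)-1-{[tert-butyl(dimethyl)silyl]oxy}-3-methylbut-3-en-1-yl]-3-methyl-1-(propan-2-yl)cyclopentan-1-ol | C=C(C)C[C@H](O[Si](C)(C)C(C)(C)C)[C@H]1[C@](O)(C(C)C)CC[C@]1(C)/C([Si](C)(C)C)=C/CO[Si](C)(C)C(C)(C)C
F5 | step 10 | (3R,3aS,4S,8R,8aS)-3-hydroxy-6,8a-dimethyl-3-(propan-2-yl)-1,2,3,3a,4,5,8,8a-octahydroazulene-4,8-diyl bis{2-[bis(2,2,2-trifluoroethoxy)phosphoryl]propanoate} | CC(C(=O)O[C@H]1CC(C)=C[C@@H](OC(=O)C(C)P(=O)(OCC(F)(F)F)OCC(F)(F)F)[C@@]2(C)CC[C@@](O)(C(C)C)[C@H]12)P(=O)(OCC(F)(F)F)OCC(F)(F)F
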